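**Retrosynthetic overview**
1. Side chain: the hydrated C10 unit is bought as hydroxycitronellal 1; the only change is α,β-dehydrogenation to enal 2 (no skeletal bond is made).
2. Pyran ring (the only ring that is formed; ring A is bought as 2',4',5'-trihydroxyacetophenone 3): disconnect C4–C4a and O1–C2, giving 2 + 3.
3. Forward, 2 and 3 condense through carbinol 4 to vinyl ortho-quinone methide 5; its catalyst-controlled O1–C2 ring closure is the key, stereodefining bond formation and gives (2S)-chromenyl methyl ketone 6.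
4. Enone Cα=Cβ: Claisen–Schmidt disconnection to 6 and ring B aldehyde 7 (THP-masked 4-hydroxybenzaldehyde); aldol adduct 8 and THP-chalcone 9 are passed in one flask on the way to target 10.
5. Ring order: rings A and B are bought, the pyran ring is closed in step 2, and the chalcone is made last so that the enone never meets the acid catalyst.

Assumption 1: 3 (CAS 1818-27-5) and 7 (CAS 74189-56-3) are taken as commercially available; 1 is the bulk fragrance chemical, used as the racemate.
Assumption 2: the sense of induction of the new catalyst is not yet known; the (R)-catalyst is written as giving the (2S)-product, and the (S)-catalyst is used instead if the first run shows the opposite.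
Catalyst of step 2 (constitution): O=P1(NS(=O)(=O)C(F)(F)F)Oc2c(-c3c(C(C)C)cc(C(C)C)cc3C(C)C)cc3ccccc3c2-c2c(O1)c(-c3c(C(C)C)cc(C(C)C)cc3C(C)C)cc3ccccc23, (R)-axis.
Handling: 6, 9 and 10 are kept out of light and air, because 2H-chromenes ring-open photochemically (which would racemise C2) and the 5,8-dihydroxy ring is a hydroquinone.

**Route**

Step 1
Reactants: 1 hydroxycitronellal ((±)-7-hydroxy-3,7-dimethyloctanal)
Product: 2 7-hydroxy-3,7-dimethyloct-2-enal (E/Z mixture)
Conditions: IBX (1.3 equiv), PhF/DMSO 2:1, 65 °C, 8 h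
Reagents that add atoms: none
Why: IBX α,β-dehydrogenation of aldehydes (capture of the enol by pentavalent iodine, then loss of 2-iodosobenzoic acid) places the new double bond in conjugation at C2=C3, leaves the tertiary alcohol alone and destroys the irrelevant C3 stereocenter of 1; the E/Z ratio does not matter because step 2 equilibrates this geometry.

Step 2
Reactants: 2 7-hydroxy-3,7-dimethyloct-2-enal (1.5 equiv, added slowly); 3 2',4',5'-trihydroxyacetophenone
Product: 6 1-[(2S)-5,8-dihydroxy-2-(4-hydroxy-4-methylpentyl)-2-methyl-2H-chromen-6-yl]ethan-1-one, via benzylic carbinol 4 (not isolated), via vinyl ortho-quinone methide 5 (not isolated)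
Conditions: (R)-3,3'-bis(2,4,6-triisopropylphenyl)-1,1'-binaphthalene-2,2'-diyl N-triflylphosphoramide C51H57F3NO5PS (5 mol%), 5 Å MS, PhMe/CH2Cl2 3:1, argon, dark, 0 °C → rt, 48 h
Reagents that add atoms: none
Why: Proposed new method: catalytic enantioselective phenol–enal chromenylation under chiral-anion control. The strong chiral Brønsted acid promotes ortho-hydroxyalkylation of 3 at C-3 (the only carbon flanked by two hydroxyls) to carbinol 4 and its dehydration to the O-protonated vinyl ortho-quinone methide 5. This cation stays paired with the phosphoramide anion through hydrogen bonds to O-4–H (the oxygen that closes the ring) and to the tertiary side-chain hydroxyl, so the anion fixes the face of the planar C-2 terminus that O-4 attacks in the oxa-6π (SN1-like) closure and tells methyl from the hydroxyalkyl arm, forming the O1–C2 bond, the pyran ring and the (2S) centre, while the acetyl-chelated 2-OH stays out. E/Z isomers of the terminus interconvert through the tertiary allyl-cation resonance form (Curtin–Hammett). The closest known reaction types are the racemic amine- or acid-promoted phenol–enal [3+3] annulation and the chiral N-triflylphosphoramide-catalysed asymmetric allylic substitution that closes 2-aryl-2-methyl-2H-chromenes from ortho-hydroxystyryl tertiary carbinols; neither has given a 2,2-dialkyl chromene enantioselectively from a phenol and an enal.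

Step 3
Reactants: 6 1-[(2S)-5,8-dihydroxy-2-(4-hydroxy-4-methylpentyl)-2-methyl-2H-chromen-6-yl]ethan-1-one; 7 4-(tetrahydro-2H-pyran-2-yloxy)benzaldehyde (1.3 equiv)
Product: 10 (E)-1-[(2S)-5,8-dihydroxy-2-(4-hydroxy-4-methylpentyl)-2-methyl-2H-chromen-6-yl]-3-(4-hydroxyphenyl)prop-2-en-1-one (CNP0322520.1), via aldol adduct 8 (not isolated), via THP-protected chalcone 9 (not isolated)
Conditions: KOH (50% aq, 12 equiv), degassed EtOH, argon, 0 °C → rt, 24 h; then 2 M aq HCl to pH 1–2, rt, 2 h
Reagents that add atoms: none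
Why: Claisen–Schmidt aldol condensation in which the enolate of the polyanion of 6 adds to the non-ionisable THP-masked aldehyde and E1cB dehydration of 8 gives the thermodynamic E-enone 9; the aryl THP acetal survives KOH and is hydrolysed at pH 1–2 at rt, where the tertiary alcohol, the chromene and the C2 ether stereocenter are untouched.

**Compound list**
1 | hydroxycitronellal, (±)-7-hydroxy-3,7-dimethyloctanal | CC(CCCC(C)(C)O)CC=O | starting material
2 | 7-hydroxy-3,7-dimethyloct-2-enal (E/Z mixture, E isomer drawn) | CC(C)(O)CCC/C(C)=C/C=O | intermediate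
3 | 2',4',5'-trihydroxyacetophenone, 1-(2,4,5-trihydroxyphenyl)ethan-1-one | CC(=O)c1cc(O)c(O)cc1O | starting material
4 | 1-[3-(1,7-dihydroxy-3,7-dimethyloct-2-en-1-yl)-2,4,5-trihydroxyphenyl]ethan-1-one (racemic carbinol, E/Z mixture, not isolated) | CC(=O)c1cc(O)c(O)c(C(O)C=C(C)CCCC(C)(C)O)c1O | intermediate
5 | 4-acetyl-2,5-dihydroxy-6-(7-hydroxy-3,7-dimethyloct-2-en-1-ylidene)cyclohexa-2,4-dien-1-one (vinyl ortho-quinone methide, drawn neutral, ion-paired in the flask, not isolated) | CC(=O)C1=C(O)C(=CC=C(C)CCCC(C)(C)O)C(=O)C(O)=C1 | intermediate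
6 | 1-[(2S)-5,8-dihydroxy-2-(4-hydroxy-4-methylpentyl)-2-methyl-2H-chromen-6-yl]ethan-1-one | CC(C)(O)CCC[C@@]1(C)C=Cc2c(O)c(C(C)=O)cc(O)c2O1 | intermediate
7 | 4-(tetrahydro-2H-pyran-2-yloxy)benzaldehyde (racemic acetal) | O=Cc1ccc(OC2CCCCO2)cc1 | starting material
8 | 1-[(2S)-5,8-dihydroxy-2-(4-hydroxy-4-methylpentyl)-2-methyl-2H-chromen-6-yl]-3-hydroxy-3-[4-(tetrahydro-2H-pyran-2-yloxy)phenyl]propan-1-one (mixture at the carbinol and acetal carbons, not isolated) | CC(C)(O)CCC[C@@]1(C)C=Cc2c(O)c(C(=O)CC(O)c3ccc(OC4CCCCO4)cc3)cc(O)c2O1 | intermediate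
9 | (E)-1-[(2S)-5,8-dihydroxy-2-(4-hydroxy-4-methylpentyl)-2-methyl-2H-chromen-6-yl]-3-[4-(tetrahydro-2H-pyran-2-yloxy)phenyl]prop-2-en-1-one (mixture at the acetal carbon, not isolated) | CC(C)(O)CCC[C@@]1(C)C=Cc2c(O)c(C(=O)/C=C/c3ccc(OC4CCCCO4)cc3)cc(O)c2O1 | intermediate
10 | (E)-1-[(2S)-5,8-dihydroxy-2-(4-hydroxy-4-methylpentyl)-2-methyl-2H-chromen-6-yl]-3-(4-hydroxyphenyl)prop-2-en-1-one | CC(C)(O)CCC[C@@]1(C)C=Cc2c(O)c(C(=O)/C=C/c3ccc(O)cc3)cc(O)c2O1 | target

**Summary**
Total step count: 3.
Longest linear sequence: 3 steps (1 → 2 → 6 → 10).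

**Steps most likely to fail, with fallbacks**

Step 2 (the proposed new method). The risks are a modest ee, because a methyl and a methylene chain must be told apart; a slow reaction of the acyl-deactivated phenol; and competition by the side-chain hydroxyl as a nucleophile. The fallback uses known chemistry, sets out from 3 (with 2) and comes back to the route at 6. Compounds 2 and 3 are heated with ethylenediammonium diacetate (10 mol%) in xylene at 140 °C, the established racemic phenol–enal annulation, which runs through the same quinone methide 5. This gives racemic 1-[5,8-dihydroxy-2-(4-hydroxy-4-methylpentyl)-2-methyl-2H-chromen-6-yl]ethan-1-one F1. The racemate is resolved by preparative supercritical-fluid chromatography on amylose tris(3,5-dimethylphenylcarbamate) with CO2/MeOH. The (S)-enantiomer is 6; 1-[(2R)-5,8-dihydroxy-2-(4-hydroxy-4-methylpentyl)-2-methyl-2H-chromen-6-yl]ethan-1-one F2 is set aside. The configuration is assigned by comparing the chiroptical data of 10 made from each enantiomer with those of the natural product.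

Step 3. The risks are air oxidation of the hydroquinone dianion of 6 in KOH and a sluggish condensation of the polyanion. The fallback sets out from 6 and comes back at 10. It gives up the protecting-group-free one-flask endgame for a stepwise protected one, so that the substrate enters the base as a monoanion and condensation and deprotection are separated.
- MOMCl (1.2 equiv) and K2CO3 in acetone (0 °C → rt) cap the free 8-OH to give 1-[(2S)-5-hydroxy-2-(4-hydroxy-4-methylpentyl)-8-(methoxymethoxy)-2-methyl-2H-chromen-6-yl]ethan-1-one F3.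
- Claisen–Schmidt condensation of F3 with commercial 4-(methoxymethoxy)benzaldehyde (KOH, EtOH/H2O, rt) passes through the aldol adduct 3-hydroxy-1-[(2S)-5-hydroxy-2-(4-hydroxy-4-methylpentyl)-8-(methoxymethoxy)-2-methyl-2H-chromen-6-yl]-3-[4-(methoxymethoxy)phenyl]propan-1-one F4.
- Dehydration of F4 gives (E)-1-[(2S)-5-hydroxy-2-(4-hydroxy-4-methylpentyl)-8-(methoxymethoxy)-2-methyl-2H-chromen-6-yl]-3-[4-(methoxymethoxy)phenyl]prop-2-en-1-one F5, which is isolated.
- Both MOM ethers of F5 are cleaved with 3 M HCl in MeOH (rt → 40 °C) to give 10.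

Step 1. The risks are over-oxidation to the dienal and incomplete conversion of the β-branched aldehyde. The fallback sets out from 1 and comes back at 2. It replaces the direct dehydrogenation by a functionalise-then-eliminate sequence.
- Enamine-mediated α-selenenylation of 1 with N-(phenylseleno)phthalimide and L-prolinamide (10 mol%) in CH2Cl2 at rt gives 7-hydroxy-3,7-dimethyl-2-(phenylselanyl)octanal F6.
- Oxidation with NaIO4 in THF/H2O (0 °C → rt) gives 7-hydroxy-3,7-dimethyl-2-(phenylseleninyl)octanal F7, which is not isolated.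
- Selenoxide syn-elimination of F7 uses the single β-hydrogen at C3 and so gives only the conjugated enal 2.

**Further compounds**
F1 | step 2 | racemic 1-[5,8-dihydroxy-2-(4-hydroxy-4-methylpentyl)-2-methyl-2H-chromen-6-yl]ethan-1-one | CC(C)(O)CCCC1(C)C=Cc2c(O)c(C(C)=O)cc(O)c2O1
F2 | step 2 | 1-[(2R)-5,8-dihydroxy-2-(4-hydroxy-4-methylpentyl)-2-methyl-2H-chromen-6-yl]ethan-1-one | CC(C)(O)CCC[C@]1(C)C=Cc2c(O)c(C(C)=O)cc(O)c2O1
F3 | step 3 | 1-[(2S)-5-hydroxy-2-(4-hydroxy-4-methylpentyl)-8-(methoxymethoxy)-2-methyl-2H-chromen-6-yl]ethan-1-one | CC(C)(O)CCC[C@@]1(C)C=Cc2c(O)c(C(C)=O)cc(OCOC)c2O1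
F4 | step 3 | 3-hydroxy-1-[(2S)-5-hydroxy-2-(4-hydroxy-4-methylpentyl)-8-(methoxymethoxy)-2-methyl-2H-chromen-6-yl]-3-[4-(methoxymethoxy)phenyl]propan-1-one | CC(C)(O)CCC[C@@]1(C)C=Cc2c(O)c(C(=O)CC(O)c3ccc(OCOC)cc3)cc(OCOC)c2O1
F5 | step 3 | (E)-1-[(2S)-5-hydroxy-2-(4-hydroxy-4-methylpentyl)-8-(methoxymethoxy)-2-methyl-2H-chromen-6-yl]-3-[4-(methoxymethoxy)phenyl]prop-2-en-1-one | CC(C)(O)CCC[C@@]1(C)C=Cc2c(O)c(C(=O)/C=C/c3ccc(OCOC)cc3)cc(OCOC)c2O1
F6 | step 1 | 7-hydroxy-3,7-dimethyl-2-(phenylselanyl)octanal | CC(C)(O)CCCC(C)C(C=O)[Se]c1ccccc1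
F7 | step 1 | 7-hydroxy-3,7-dimethyl-2-(phenylseleninyl)octanal | CC(C)(O)CCCC(C)C(C=O)[Se](=O)c1ccccc1
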